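## Retrosynthetic overview
- **12** ⇐ AcOH opening of the spiro-epoxide of valtrate (**11**), which gives C8‑OH and C10‑OAc.
- **11** ⇐ Stille installation of CH2OAc (C11) on the dienyl enol triflate ⇐ carbenoid epoxidation of the C8 ketone ⇐ C7 acyloxylation ⇐ aldol condensation that closes the cyclopentene.
- Key bond: the C8–C9 bond forms by radical hydroacylation of the Achmatowicz acyloxypyranone **3** with masked malondialdehyde **5**. The pyran ring (with the C1 acylal) is built first from furfuryl alcohol, and the cyclopentene is built second.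

Assumption: 2‑(1,3‑dioxolan‑2‑yl)ethanol is available as a commercial starting material, and Bu3SnCH2OAc is made from Bu3SnCH2OH and Ac2O.

## Route

**Step 1**
Reactants: 1, furfuryl alcohol
Product: 2, (±)-6-hydroxy-2H-pyran-3(6H)-one
Conditions: NBS, NaHCO3, NaOAc, THF/H2O, 0 °C
Reagents that add atoms: water, O
Why: Achmatowicz oxidative ring expansion. It creates the pyran ring with the C1 hemiacetal, the C4 ketone and the C5=C9 enone in one step.

**Step 2**
Reactants: 2
Product: 3, (6S)-6-(isovaleryloxy)-2H-pyran-3(6H)-one
Conditions: (iPrCH2CO)2O, chiral isothiourea catalyst (5 mol%), iPr2NEt, CH2Cl2, –20 °C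
Reagents that add atoms: isovaleric anhydride, CC(C)CC(=O)OC(=O)CC(C)C
Why: the lactol anomerizes rapidly, so enantioselective acylation gives the C1 acylal as a single enantiomer. This is the only stereocenter set by a catalyst.
Proposed new method: dynamic kinetic resolution of the lactol. Rapid ring-chain or anomer equilibration lets a chiral acyl-transfer catalyst acylate one enantiomer selectively. The closest known reaction is isothiourea-catalysed kinetic resolution of secondary alcohols.

**Step 3**
Reactants: 4, 2-(1,3-dioxolan-2-yl)ethanol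
Product: 5, 2-(1,3-dioxolan-2-yl)acetaldehyde
Conditions: Dess–Martin periodinane, NaHCO3, CH2Cl2, 0 °C; use the crude aldehyde immediately
Reagents that add atoms: none
Why: a standard oxidation to the masked C6–C7–C8 fragment. C6 is held as a dioxolane and C8 is the aldehyde.

**Step 4 (key radical step)**
Reactants: 3 and 5
Product: 6, (6S)-6-(isovaleryloxy)-5-[3-(1,3-dioxolan-2-yl)-2-oxopropyl]… (see SMILES). It is the 1,4-diketone with the C9 side chain trans to the C1 OiVal.
Conditions: tetrabutylammonium decatungstate (TBADT, 2 mol%), MeCN, 390 nm LEDs, 23 °C; 5 (2.5 equiv)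
Reagents that add atoms: none (the H comes from hydrogen-atom transfer)
Why: Giese-type hydroacylation. HAT from the aldehyde gives a nucleophilic acyl radical that adds to C9, the β-carbon of the enone. The radical adds anti to the pseudo-axial anomeric OiVal, which sets C9 trans to C1. The resulting α-keto radical takes back the H from the reduced decatungstate.

**Step 5**
Reactants: 6
Product: 7, the bicyclic cyclopenta[c]pyranone. Ring A has C5=C6 conjugated to the C4 ketone and a C8 ketone, with C1-OiVal trans to the C9–C8 bond.
Conditions: 1) 1 M HCl, THF, 40 °C; 2) pyrrolidine (20 mol%), AcOH (20 mol%), CH2Cl2, 23 °C, one pot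
Reagents that add atoms: none (water is lost again)
Why: acetal hydrolysis gives the C6 aldehyde. Intramolecular enamine aldol then condenses the C5 α-carbon onto C6 in a 5-exo closure. Dehydration gives the C5=C6 enone.

**Step 6**
Reactants: 7
Product: 8, the C7-isovaleryloxy diketone (C7–O trans to C9–C1)
Conditions: KHMDS (1.05 equiv), THF, –78 °C; then (iPrCH2CO2)2 in THF, –78 → –40 °C
Reagents that add atoms: diisovaleryl peroxide, CC(C)CC(=O)OOC(=O)CC(C)C
Why: kinetic deprotonation at C7 (α to the C8 ketone and γ to the enone) gives a dienolate. Electrophilic oxygen transfer from the diacyl peroxide occurs on the face anti to the pyran ring, so C7–O is trans to C9–C1.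
Proposed new method: O-acyloxylation of a cross-conjugated dienolate with a diacyl peroxide. The mechanism is SN2 at the peroxide O–O bond, and the closest known reaction is Rubottom-type α-benzoyloxylation with dibenzoyl peroxide.

**Step 7**
Reactants: 8
Product: 9, the spiro-epoxide (C8/C10) enone with O cis to C1
Conditions: CH2ClI, MeLi·LiBr, THF, –78 → 0 °C
Reagents that add atoms: chloroiodomethane, ClCI (supplies C10)
Why: LiCH2Cl is non-basic, so it adds to the more electrophilic C8 ketone without enolizing the α-acyloxy ketone (Barluenga/Matteson-type epoxidation). It adds from the face anti to C9–C1, and the chlorohydrin alkoxide closes to the epoxide with O cis to C1.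

**Step 8**
Reactants: 9
Product: 10, the dienyl enol triflate (C3=C4(OTf)–C5=C6)
Conditions: KHMDS, THF, –78 °C; then Comins' reagent
Reagents that add atoms: 2-[N,N-bis(trifluoromethylsulfonyl)amino]-5-chloropyridine, O=S(=O)(C(F)(F)F)N(S(=O)(=O)C(F)(F)F)c1ccc(Cl)cn1 (supplies Tf)
Why: kinetic deprotonation at the α'-CH2 (C3, flanked by O2 and the C4 ketone) followed by O-triflation. This sets the O2–C3=C4 enol ether and the C5=C6 diene in one step.

**Step 9**
Reactants: 10
Product: 11, valtrate
Conditions: Bu3SnCH2OAc, Pd(PPh3)4 (5 mol%), CuI, LiCl, DMF, 50 °C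
Reagents that add atoms: (acetoxymethyl)tributylstannane, CCCC[Sn](CCCC)(CCCC)COC(C)=O (supplies C11–OAc)
Why: the diene geometry is unchanged, and the neutral Stille conditions spare the esters, epoxide and acylal.
Proposed new method: Stille transfer of an α-acyloxymethyl group to a vinyl triflate, with a Cu co-catalyst speeding transmetalation. The closest known reaction is Stille coupling of Bu3SnCH2OR (R = Bn, MOM) with vinyl triflates.

**Step 10**
Reactants: 11
Product: 12, 10-acetoxyvaltrathydrin
Conditions: AcOH, NaOAc (cat.), 40 °C
Reagents that add atoms: acetic acid, CC(=O)O (supplies C10–OAc)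
Why: acetate opens the spiro-epoxide by SN2 at the primary C10. C8 is untouched, so the tertiary alcohol keeps its configuration.

## Compound list
1 | furfuryl alcohol | OCc1ccco1 | starting material
2 | (±)-6-hydroxy-2H-pyran-3(6H)-one | O=C1COC(O)C=C1 | intermediate
3 | (6S)-6-(isovaleryloxy)-2H-pyran-3(6H)-one | O=C1CO[C@@H](OC(=O)CC(C)C)C=C1 | intermediate
4 | 2-(1,3-dioxolan-2-yl)ethanol | OCCC1OCCO1 | starting material
5 | 2-(1,3-dioxolan-2-yl)acetaldehyde | O=CCC1OCCO1 | intermediate
6 | 1,4-diketone adduct (C9–C8 bond) | O=C1CO[C@@H](OC(=O)CC(C)C)[C@H](C(=O)CC2OCCO2)C1 | intermediate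
7 | cyclopenta[c]pyranone enone-ketone | O=C1CO[C@@H](OC(=O)CC(C)C)[C@H]2C1=CCC2=O | intermediate
8 | 7-isovaleryloxy analogue of 7 | O=C1CO[C@@H](OC(=O)CC(C)C)[C@H]2C1=C[C@H](OC(=O)CC(C)C)C2=O | intermediate
9 | spiro-epoxy enone | O=C1CO[C@@H](OC(=O)CC(C)C)[C@H]2C1=C[C@H](OC(=O)CC(C)C)[C@]23CO3 | intermediate
10 | dienyl enol triflate | FC(F)(F)S(=O)(=O)OC1=CO[C@@H](OC(=O)CC(C)C)[C@H]2C1=C[C@H](OC(=O)CC(C)C)[C@]23CO3 | intermediate
11 | valtrate | CC(=O)OCC1=CO[C@@H](OC(=O)CC(C)C)[C@H]2C1=C[C@H](OC(=O)CC(C)C)[C@]23CO3 | intermediate
12 | 10-acetoxyvaltrathydrin | CC(=O)OCC1=CO[C@@H](OC(=O)CC(C)C)[C@H]2C1=C[C@H](OC(=O)CC(C)C)[C@]2(O)COC(C)=O | target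

## Totals
Total steps: 10. Longest linear sequence: 9 (steps 1, 2, 4, 5, 6, 7, 8, 9, 10).

## Three steps most likely to fail
1. **Step 4 (radical hydroacylation).** Risks are HAT at the acetal or acylal C–H, instability of the β-alkoxy aldehyde 5, and diastereoselectivity. Fallback: an NHC-catalysed Stetter reaction of 5 with 3, which makes the same C8–C9 bond by polar acyl-anion conjugate addition, again anti to the anomeric acyloxy group.
2. **Step 5 (aldol condensation).** It may give the C6=C7 enone isomer, or lose isovalerate by E1cB at the acidic C9–H. Fallback: carry C8 as a protected alcohol by using an α-silyloxy radical in step 4 (HAT from the TBS ether of 3,3-dimethoxypropan-1-ol). Close ring A by aldol, then oxidize C8–OTBS to the ketone afterwards.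
3. **Step 7 (C8 face selectivity).** The C7–OiVal on the top face may direct the carbenoid to the wrong face. Fallback: Peterson methylenation of the C8 ketone in 8, OsO4 dihydroxylation anti to the C7–OiVal before the dienol ether is made, then selective primary acetylation with Ac2O/pyridine. This gives the C8‑OH/C10‑OAc pattern without an epoxide.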